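**Assumption:** both enantiomers of the Shi ketone and of the CBS catalyst are purchasable catalysts, and small reagents (MeI, vinylmagnesium bromide, 2-methylbut-2-ene and the like) are bought.

## Retrosynthetic overview

1. The last C–C bond is the one between the ethylene bridge and C5 of the azulene. It is made by adding the benzoxepinyl-ethyllithium 40 to the vinylogous ester 21, followed by acid transposition (Stork–Danheiser); the C7 carbinol then comes from a CBS reduction.
2. Azulene half 21: both five-membered rings come from one Pauson–Khand reaction of enyne 6. The seven-membered ring follows by a two-carbon ring expansion (dichloroketene [2+2], retro-aldol). The C1 carbinol is set by convex-face hydration.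
3. Benzoxepine half 39: the oxepane and then the cyclohexanone form in one Me3SiOTf-triggered epoxide cascade of the diepoxy silyl enol ether 33. The two epoxides come from two Shi epoxidations of opposite sense; the C7 carbinol from equatorial MeLi addition.
4. Building blocks: 5-bromopent-2-yne, acrolein, hex-1-en-5-yne and ethyl 3-iodopropanoate.

## Part A – azulene half (steps 1–15)

**Step 1**
Reactants: 1 5-bromopent-2-yne; 2 acrolein
Product: 4 (±)-oct-1-en-6-yn-3-ol, via Grignard reagent 3 (not isolated)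
Conditions: Mg, THF, rt; then 2, –78 °C; aq. NH4Cl
Reagents that add atoms: none
Why: Grignard formation and 1,2-addition to the enal give the racemic allylic alcohol that carries all eight skeletal carbons of the two five-membered rings.

**Step 2**
Reactants: 4 (±)-oct-1-en-6-yn-3-ol
Product: 5 (3R)-oct-1-en-6-yn-3-ol
Conditions: Ti(OiPr)4, L-(+)-diisopropyl tartrate, t-BuOOH (0.6 equiv), 4 Å molecular sieves, CH2Cl2, –20 °C
Reagents that add atoms: none
Why: Sharpless kinetic resolution; with the L-(+)-tartrate the (S)-alcohol is epoxidised fast and the (R)-alcohol is recovered in high ee, which fixes the absolute configuration of this half.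

**Step 3**
Reactants: 5 (3R)-oct-1-en-6-yn-3-ol
Product: 6 tert-butyldimethyl{[(3R)-oct-1-en-6-yn-3-yl]oxy}silane
Conditions: t-BuMe2SiCl, imidazole, DMF, rt
Reagents that add atoms: tert-butyldimethylsilyl chloride, CC(C)(C)[Si](C)(C)Cl
Why: Silyl ether formation gives a bulky allylic substituent that steers the next cyclisation.

**Step 4**
Reactants: 6 silyl ether
Product: 7 (6R,6aR)-6-[(tert-butyldimethylsilyl)oxy]-3-methyl-4,5,6,6a-tetrahydropentalen-2(1H)-one
Conditions: Co2(CO)8 (10 mol%), tetramethylthiourea (60 mol%), CO (1 atm), benzene, 70 °C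
Reagents that add atoms: carbon monoxide, [C-]#[O+]
Why: Intramolecular Pauson–Khand [2+2+1] cycloaddition; the allylic silyloxy group takes the exo position, so H-6a is set cis to it (minor isomer removed by chromatography).

**Step 5**
Reactants: 7 bicyclic enone
Product: 9 (3aR,4R,6aR)-4-[(tert-butyldimethylsilyl)oxy]-1,1-dimethylhexahydropentalen-2(1H)-one, via lithium enolate 8 (not isolated)
Conditions: Li, t-BuOH (1 equiv), NH3(l)/THF, –78 °C; then MeI, –78 → –33 °C
Reagents that add atoms: iodomethane, CI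
Why: Dissolving-metal reductive alkylation; protonation at the β-carbon gives the cis-fused bicycle (trans is prohibitively strained) and the regiospecific enolate is methylated to the gem-dimethyl ketone.

**Step 6**
Reactants: 9 silyloxy ketone
Product: 10 (3a'R,4'R,6a'R)-1',1'-dimethylhexahydro-1'H-spiro[1,3-dioxolane-2,2'-pentalen]-4'-ol
Conditions: HOCH2CH2OH, TsOH·H2O, benzene, reflux (Dean–Stark)
Reagents that add atoms: ethane-1,2-diol, OCCO
Why: Acid-catalysed ketalisation masks the hindered ketone while the same acid cleaves the silyl ether.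

**Step 7**
Reactants: 10 hydroxy ketal
Product: 11 (3a'R,6a'R)-1',1'-dimethyltetrahydro-1'H-spiro[1,3-dioxolane-2,2'-pentalen]-4'(5'H)-one
Conditions: Dess–Martin periodinane, NaHCO3, CH2Cl2, rt
Reagents that add atoms: none
Why: Dess–Martin oxidation; the α-centre C3a' cannot be lost because only the cis-fused bicyclo[3.3.0]octane is accessible.

**Step 8**
Reactants: 11 keto ketal
Product: 12 (3a'R,6a'R)-1',1'-dimethyl-4'-methylidenehexahydro-1'H-spiro[1,3-dioxolane-2,2'-pentalene]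
Conditions: Ph3PCH3Br, KOtBu, THF, 0 °C → rt
Reagents that add atoms: methyltriphenylphosphonium bromide, C[P+](c1ccccc1)(c1ccccc1)c1ccccc1.[Br-]
Why: Wittig methylenation of the only free ketone.

**Step 9**
Reactants: 12 methylidene ketal
Product: 14 (3aR,4R,6aR)-4-hydroxy-1,1,4-trimethylhexahydropentalen-2(1H)-one, via tertiary alcohol ketal 13 (not isolated)
Conditions: Co(acac)2 (20 mol%), PhSiH3, O2 (1 atm), i-PrOH/THF, rt; then PPTS, acetone/H2O, 60 °C
Reagents that add atoms: dioxygen, O=O; water, O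
Why: Mukaiyama hydration (hydrogen-atom transfer, then O2 trapping); the tertiary radical is trapped on the convex face, so the hydroxyl ends up cis to the ring-fusion hydrogens and the methyl on the concave side; the ketal is then hydrolysed.

**Step 10**
Reactants: 14 hydroxy ketone
Product: 15 trimethyl{[(3aS,4R,6aR)-1,1,4-trimethyl-4-[(trimethylsilyl)oxy]-1,3a,4,5,6,6a-hexahydropentalen-2-yl]oxy}silane
Conditions: Me3SiOTf (2.5 equiv), Et3N, CH2Cl2, 0 °C
Reagents that add atoms: trimethylsilyl trifluoromethanesulfonate, C[Si](C)(C)OS(=O)(=O)C(F)(F)F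
Why: Soft enolisation and silylation; the ketone can enolise only away from the quaternary carbon, and the tertiary alcohol is capped at the same time.

**Step 11**
Reactants: 15 bis-silyl compound
Product: 16 tricyclic dichlorocyclobutanone (2,2-dichlorocyclobutanone fused across C2–C3 of 15, CCl2 on the silyloxy carbon, both new bonds on the convex face)
Conditions: Cl2CHCOCl, Et3N, hexane, rt (slow addition)
Reagents that add atoms: dichloroacetyl chloride, O=C(Cl)C(Cl)Cl
Why: Ketene–enol ether [2+2] cycloaddition; the nucleophilic β-carbon of the enol ether bonds to the ketene carbonyl carbon, which fixes the regiochemistry.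

**Step 12**
Reactants: 16 dichlorocyclobutanone
Product: 18 (1R,3aR,8aR)-1-hydroxy-1,4,4-trimethylhexahydroazulene-5,7(1H,6H)-dione, via dechlorinated cyclobutanone 17 (not isolated)
Conditions: Zn dust, AcOH, i-PrOH/H2O, 0 °C → rt; then 80 °C
Reagents that add atoms: none
Why: Reductive dechlorination, then desilylation with retro-aldol cleavage of the ring-fusion bond; this two-carbon ring expansion gives the cycloheptane-1,3-dione without touching the stereocentres.

**Step 13**
Reactants: 18 hydroxy dione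
Product: 19 (1R,3aR,8aR)-1-hydroxy-1,4,4,6-tetramethylhexahydroazulene-5,7(1H,6H)-dione (C6 epimers)
Conditions: MeI, K2CO3, acetone, reflux
Reagents that add atoms: iodomethane, CI
Why: C-alkylation of the 1,3-dione at the doubly activated C6.

**Step 14**
Reactants: 19 methyl dione
Product: 20 (1R,3aR,8aR)-1-hydroxy-7-methoxy-1,4,4,6-tetramethyl-2,3,3a,4,8,8a-hexahydroazulen-5(1H)-one
Conditions: Me2SO4, K2CO3, acetone, rt
Reagents that add atoms: dimethyl sulfate, COS(=O)(=O)OC
Why: O-alkylation of the dione enolate at the oxygen remote from the gem-dimethyl group gives the vinylogous ester whose carbonyl sits next to CMe2.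

**Step 15**
Reactants: 20 vinylogous ester
Product: 21 (1R,3aR,8aR)-7-methoxy-1,4,4,6-tetramethyl-1-[(triethylsilyl)oxy]-2,3,3a,4,8,8a-hexahydroazulen-5(1H)-one
Conditions: Et3SiOTf, 2,6-lutidine, CH2Cl2, –78 → 0 °C
Reagents that add atoms: triethylsilyl trifluoromethanesulfonate, CC[Si](CC)(CC)OS(=O)(=O)C(F)(F)F
Why: Silylation of the tertiary alcohol so that it does not quench the organolithium in the coupling.

## Part B – benzoxepine half (steps 16–28)

**Step 16**
Reactants: 22 hex-1-en-5-yne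
Product: 24 (1E)-1-iodo-2-methylhexa-1,5-diene, via vinylalane 23 (not isolated)
Conditions: Me3Al, Cp2ZrCl2 (25 mol%), CH2Cl2, 0 °C → rt; then I2, THF, –30 °C
Reagents that add atoms: trimethylaluminium, C[Al](C)C; iodine, II
Why: Negishi zirconium-catalysed carboalumination adds Me and Al syn across the alkyne only, and iodinolysis with retention gives the E-trisubstituted vinyl iodide.

**Step 17**
Reactants: 24 vinyl iodide; 25 ethyl 3-iodopropanoate
Product: 27 ethyl (4E)-5-methylnona-4,8-dienoate, via organozinc iodide 26 (not isolated)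
Conditions: 25, Zn dust (activated with BrCH2CH2Br and Me3SiCl), THF/DMA, 40 °C; then 24, Pd(PPh3)4 (5 mol%), 40 °C
Reagents that add atoms: none
Why: Negishi cross-coupling of the zinc homoenolate with retention of the alkene geometry.

**Step 18**
Reactants: 27 dienoate
Product: 28 (4E)-N-methoxy-N,5-dimethylnona-4,8-dienamide
Conditions: MeNHOMe·HCl, i-PrMgCl, THF, –20 → 0 °C
Reagents that add atoms: N,O-dimethylhydroxylamine hydrochloride, CNOC.Cl
Why: Weinreb amide formation before any epoxide is present.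

**Step 19**
Reactants: 28 Weinreb amide
Product: 29 3-[(2R,3R)-3-(but-3-en-1-yl)-3-methyloxiran-2-yl]-N-methoxy-N-methylpropanamide
Conditions: Shi ketone (1,2:4,5-di-O-isopropylidene-β-D-erythro-2,3-hexodiulo-2,6-pyranose, 30 mol%), KHSO5 (Oxone), K2CO3, Bu4NHSO4, aq. Na2B4O7 buffer, MeCN/CH2(OMe)2, 0 °C
Reagents that add atoms: potassium peroxymonosulfate, [K+].OOS(=O)(=O)[O-]
Why: Shi asymmetric epoxidation; the dioxirane from the D-fructose-derived ketone gives the (R,R)-epoxide of the trisubstituted alkene and leaves the terminal alkene alone.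

**Step 20**
Reactants: 29 mono-epoxide
Product: 30 N-methoxy-N-methyl-3-[(2R,3R)-3-methyl-3-(4-methylpent-3-en-1-yl)oxiran-2-yl]propanamide
Conditions: 2-methylbut-2-ene (excess), second-generation Grubbs catalyst (5 mol%), CH2Cl2, 40 °C
Reagents that add atoms: 2-methylbut-2-ene, CC=C(C)C
Why: Olefin cross-metathesis turns the terminal alkene into the isopropylidene terminus only after the first epoxide is in place, so the two epoxides can be set independently.

**Step 21**
Reactants: 30 epoxy alkene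
Product: 31 3-[(2R,3R)-3-{2-[(2S)-3,3-dimethyloxiran-2-yl]ethyl}-3-methyloxiran-2-yl]-N-methoxy-N-methylpropanamide
Conditions: enantiomeric Shi ketone (1,2:4,5-di-O-isopropylidene-β-L-erythro-2,3-hexodiulo-2,6-pyranose, 30 mol%), KHSO5, K2CO3, Bu4NHSO4, aq. Na2B4O7 buffer, MeCN/CH2(OMe)2, 0 °C
Reagents that add atoms: potassium peroxymonosulfate, [K+].OOS(=O)(=O)[O-]
Why: Shi epoxidation under catalyst control; the L-series ketone gives the (S)-terminal epoxide, the configuration later found at C3 of the oxepane.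

**Step 22**
Reactants: 31 diepoxy amide
Product: 32 5-[(2R,3R)-3-{2-[(2S)-3,3-dimethyloxiran-2-yl]ethyl}-3-methyloxiran-2-yl]pent-1-en-3-one
Conditions: CH2=CHMgBr, THF, –78 → 0 °C; inverse quench into cold aq. NH4Cl
Reagents that add atoms: vinylmagnesium bromide, C=C[Mg]Br
Why: Weinreb ketone synthesis; the chelated tetrahedral intermediate stops at the vinyl ketone and the trisubstituted epoxides are inert at low temperature.

**Step 23**
Reactants: 32 vinyl ketone
Product: 33 {[(3Z)-1-[(2R,3R)-3-{2-[(2S)-3,3-dimethyloxiran-2-yl]ethyl}-3-methyloxiran-2-yl]hepta-3,6-dien-3-yl]oxy}trimethylsilane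
Conditions: CH2=CHMgBr, CuBr·SMe2 (10 mol%), Me3SiCl, HMPA, THF, –78 °C; Et3N, pentane work-up
Reagents that add atoms: vinylmagnesium bromide, C=C[Mg]Br; chlorotrimethylsilane, C[Si](C)(C)Cl
Why: Copper-catalysed conjugate addition with in situ silylation gives the silyl enol ether regiospecifically on the side that will become C6 (its geometry is of no consequence).

**Step 24**
Reactants: 33 diepoxy silyl enol ether
Product: 35 (3S,5aR,6R,9aR)-3-hydroxy-2,2,5a-trimethyl-6-(prop-2-en-1-yl)octahydro-1-benzoxepin-7(2H)-one, via trimethylsilyl ether 34 (not isolated)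
Conditions: Me3SiOTf (1.1 equiv), 2,6-di-tert-butyl-4-methylpyridine, CH2Cl2, –78 °C; then K2CO3, MeOH, 0 °C → rt
Reagents that add atoms: none
Why: Lewis-acid-triggered tandem oxa-/carbacyclisation; the internal epoxide oxygen opens the silylated terminal epoxide at its tertiary carbon (oxepane), the resulting epoxonium ion is opened with inversion at C5a by the enol ether through a chair (trans ring fusion), so C3, C5a and C9a follow from the two epoxides, and K2CO3/MeOH removes the silyl group and equilibrates C6 to the equatorial allyl isomer.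

**Step 25**
Reactants: 35 hydroxy ketone
Product: 36 (3S,5aR,6R,7S,9aR)-2,2,5a,7-tetramethyl-6-(prop-2-en-1-yl)decahydro-1-benzoxepine-3,7-diol
Conditions: MeLi (3.5 equiv), CeCl3, THF, –78 °C
Reagents that add atoms: methyllithium, [Li]C
Why: Organocerium 1,2-addition; axial attack is blocked by the 1,3-syn-axial angular methyl, so the methyl enters equatorially and the new hydroxyl is axial, cis to that methyl (7S).

**Step 26**
Reactants: 36 diol
Product: 37 (3S,5aR,6R,7S,9aR)-2,2,5a,7-tetramethyl-6-(prop-2-en-1-yl)-3,7-bis[(triethylsilyl)oxy]decahydro-1-benzoxepine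
Conditions: Et3SiOTf (3 equiv), 2,6-lutidine, CH2Cl2, –78 °C → rt
Reagents that add atoms: triethylsilyl trifluoromethanesulfonate, CC[Si](CC)(CC)OS(=O)(=O)C(F)(F)F
Why: Silylation of both alcohols; the tertiary one must be capped or it would close a tetrahydrofuran onto the side chain in step 28.

**Step 27**
Reactants: 37 bis-silyl ether
Product: 38 2-[(3S,5aR,6R,7S,9aR)-2,2,5a,7-tetramethyl-3,7-bis[(triethylsilyl)oxy]decahydro-1-benzoxepin-6-yl]ethan-1-ol
Conditions: O3, CH2Cl2/MeOH, –78 °C; then NaBH4, –78 → 0 °C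
Reagents that add atoms: ozone, [O-][O+]=O
Why: Ozonolysis of the only alkene with reductive work-up shortens the allyl group to the two-carbon bridge.

**Step 28**
Reactants: 38 primary alcohol
Product: 39 (3S,5aR,6R,7S,9aR)-6-(2-iodoethyl)-2,2,5a,7-tetramethyl-3,7-bis[(triethylsilyl)oxy]decahydro-1-benzoxepine
Conditions: I2, PPh3, imidazole, CH2Cl2, 0 °C → rt
Reagents that add atoms: iodine, II
Why: Appel-type iodination of the primary alcohol.

## Part C – coupling and end game (steps 29–31)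

**Step 29**
Reactants: 39 iodide; 21 vinylogous ester
Product: 42 (1R,3aR,8aR)-1,4,4,6-tetramethyl-5-{2-[(3S,5aR,6R,7S,9aR)-2,2,5a,7-tetramethyl-3,7-bis[(triethylsilyl)oxy]decahydro-1-benzoxepin-6-yl]ethyl}-1-[(triethylsilyl)oxy]-2,3,3a,4,8,8a-hexahydroazulen-7(1H)-one, via organolithium 40 (not isolated), via carbinol adduct 41 (not isolated)
Conditions: t-BuLi (2.1 equiv), Et2O/pentane, –78 °C; then 21, THF, –78 → –20 °C; then 0.5 M aq. HCl, THF, 0 °C
Reagents that add atoms: none
Why: Iodine–lithium exchange, 1,2-addition to the only carbonyl and acid-induced Stork–Danheiser transposition join the C16 and C14 halves and place the tetrasubstituted alkene and the C7 ketone exactly where the target needs them.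

**Step 30**
Reactants: 42 enone
Product: 43 (1R,3aR,7S,8aR)-7-hydroxy allylic alcohol (the 3,7-bis- and 1-triethylsilyl ethers of the target)
Conditions: (R)-2-methyl-CBS-oxazaborolidine [(3aR)-1-methyl-3,3-diphenyltetrahydro-1H,3H-pyrrolo[1,2-c][1,3,2]oxazaborole] (0.3 equiv), BH3·SMe2, THF, –30 °C
Reagents that add atoms: none
Why: Corey–Bakshi–Shibata reduction; the α-methyl alkenyl carbon acts as the large group and CH2-8 as the small one, so the (R)-catalyst delivers hydride to give the 7S alcohol with 1,2-selectivity.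

**Step 31**
Reactants: 43 tris-silyl ether
Product: 44 target, (3S,5aR,6R,7S,9aR)-6-{2-[(1R,3aR,7S,8aR)-1,7-dihydroxy-1,4,4,6-tetramethyl-1,2,3,3a,4,7,8,8a-octahydroazulen-5-yl]ethyl}-2,2,5a,7-tetramethyldecahydro-1-benzoxepine-3,7-diol
Conditions: Bu4NF, THF, rt → 40 °C
Reagents that add atoms: none
Why: Fluoride-mediated cleavage of the three triethylsilyl ethers under non-acidic conditions, which spares the allylic alcohol.

## Compound list

1 | 5-bromopent-2-yne | CC#CCCBr | starting material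
2 | acrolein | C=CC=O | starting material
3 | pent-3-yn-1-ylmagnesium bromide | CC#CCC[Mg]Br | intermediate
4 | (±)-oct-1-en-6-yn-3-ol | C=CC(O)CCC#CC | intermediate
5 | (3R)-oct-1-en-6-yn-3-ol | C=C[C@H](O)CCC#CC | intermediate
6 | tert-butyldimethyl{[(3R)-oct-1-en-6-yn-3-yl]oxy}silane | C=C[C@H](O[Si](C)(C)C(C)(C)C)CCC#CC | intermediate
7 | (6R,6aR)-6-[(tert-butyldimethylsilyl)oxy]-3-methyl-4,5,6,6a-tetrahydropentalen-2(1H)-one | CC1=C2CC[C@@H](O[Si](C)(C)C(C)(C)C)[C@@H]2CC1=O | intermediate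
8 | lithium enolate of the cis-fused 1-methyl ketone | CC1=C(O[Li])C[C@H]2[C@H](O[Si](C)(C)C(C)(C)C)CC[C@@H]12 | intermediate
9 | (3aR,4R,6aR)-4-[(tert-butyldimethylsilyl)oxy]-1,1-dimethylhexahydropentalen-2(1H)-one | CC1(C)C(=O)C[C@H]2[C@H](O[Si](C)(C)C(C)(C)C)CC[C@@H]12 | intermediate
10 | (3a'R,4'R,6a'R)-1',1'-dimethylhexahydro-1'H-spiro[1,3-dioxolane-2,2'-pentalen]-4'-ol | CC1(C)C2(OCCO2)C[C@H]3[C@H](O)CC[C@@H]13 | intermediate
11 | (3a'R,6a'R)-1',1'-dimethyltetrahydro-1'H-spiro[1,3-dioxolane-2,2'-pentalen]-4'(5'H)-one | CC1(C)C2(OCCO2)C[C@H]3C(=O)CC[C@@H]13 | intermediate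
12 | (3a'R,6a'R)-1',1'-dimethyl-4'-methylidenehexahydro-1'H-spiro[1,3-dioxolane-2,2'-pentalene] | CC1(C)C2(OCCO2)C[C@H]3C(=C)CC[C@@H]13 | intermediate
13 | (3a'R,4'R,6a'R)-1',1',4'-trimethylhexahydro-1'H-spiro[1,3-dioxolane-2,2'-pentalen]-4'-ol | CC1(C)C2(OCCO2)C[C@H]3[C@](C)(O)CC[C@@H]13 | intermediate
14 | (3aR,4R,6aR)-4-hydroxy-1,1,4-trimethylhexahydropentalen-2(1H)-one | CC1(C)C(=O)C[C@H]2[C@](C)(O)CC[C@@H]12 | intermediate
15 | trimethyl{[(3aS,4R,6aR)-1,1,4-trimethyl-4-[(trimethylsilyl)oxy]-1,3a,4,5,6,6a-hexahydropentalen-2-yl]oxy}silane | CC1(C)C(O[Si](C)(C)C)=C[C@H]2[C@](C)(O[Si](C)(C)C)CC[C@@H]12 | intermediate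
16 | tricyclic 2,2-dichlorocyclobutanone from 15 (CCl2 on the silyloxy carbon, new bonds on the convex face) | CC1(C)[C@]2(O[Si](C)(C)C)C(Cl)(Cl)C(=O)[C@@H]2[C@H]3[C@](C)(O[Si](C)(C)C)CC[C@@H]13 | intermediate
17 | the same cyclobutanone without chlorine | CC1(C)[C@]2(O[Si](C)(C)C)CC(=O)[C@@H]2[C@H]3[C@](C)(O[Si](C)(C)C)CC[C@@H]13 | intermediate
18 | (1R,3aR,8aR)-1-hydroxy-1,4,4-trimethylhexahydroazulene-5,7(1H,6H)-dione | CC1(C)C(=O)CC(=O)C[C@H]2[C@](C)(O)CC[C@@H]12 | intermediate
19 | (1R,3aR,8aR)-1-hydroxy-1,4,4,6-tetramethylhexahydroazulene-5,7(1H,6H)-dione (C6 epimers) | CC1(C)C(=O)C(C)C(=O)C[C@H]2[C@](C)(O)CC[C@@H]12 | intermediate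
20 | (1R,3aR,8aR)-1-hydroxy-7-methoxy-1,4,4,6-tetramethyl-2,3,3a,4,8,8a-hexahydroazulen-5(1H)-one | COC1=C(C)C(=O)C(C)(C)[C@@H]2CC[C@@](C)(O)[C@@H]2C1 | intermediate
21 | (1R,3aR,8aR)-7-methoxy-1,4,4,6-tetramethyl-1-[(triethylsilyl)oxy]-2,3,3a,4,8,8a-hexahydroazulen-5(1H)-one | COC1=C(C)C(=O)C(C)(C)[C@@H]2CC[C@@](C)(O[Si](CC)(CC)CC)[C@@H]2C1 | intermediate
22 | hex-1-en-5-yne | C=CCCC#C | starting material
23 | dimethyl[(1E)-2-methylhexa-1,5-dien-1-yl]alumane | C=CCC/C(C)=C/[Al](C)C | intermediate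
24 | (1E)-1-iodo-2-methylhexa-1,5-diene | C=CCC/C(C)=C/I | intermediate
25 | ethyl 3-iodopropanoate | CCOC(=O)CCI | starting material
26 | (3-ethoxy-3-oxopropyl)zinc iodide | CCOC(=O)CC[Zn]I | intermediate
27 | ethyl (4E)-5-methylnona-4,8-dienoate | C=CCC/C(C)=C/CCC(=O)OCC | intermediate
28 | (4E)-N-methoxy-N,5-dimethylnona-4,8-dienamide | C=CCC/C(C)=C/CCC(=O)N(C)OC | intermediate
29 | 3-[(2R,3R)-3-(but-3-en-1-yl)-3-methyloxiran-2-yl]-N-methoxy-N-methylpropanamide | C=CCC[C@@]1(C)O[C@@H]1CCC(=O)N(C)OC | intermediate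
30 | N-methoxy-N-methyl-3-[(2R,3R)-3-methyl-3-(4-methylpent-3-en-1-yl)oxiran-2-yl]propanamide | CC(C)=CCC[C@@]1(C)O[C@@H]1CCC(=O)N(C)OC | intermediate
31 | 3-[(2R,3R)-3-{2-[(2S)-3,3-dimethyloxiran-2-yl]ethyl}-3-methyloxiran-2-yl]-N-methoxy-N-methylpropanamide | CC1(C)O[C@H]1CC[C@@]2(C)O[C@@H]2CCC(=O)N(C)OC | intermediate
32 | 5-[(2R,3R)-3-{2-[(2S)-3,3-dimethyloxiran-2-yl]ethyl}-3-methyloxiran-2-yl]pent-1-en-3-one | CC1(C)O[C@H]1CC[C@@]2(C)O[C@@H]2CCC(=O)C=C | intermediate
33 | {[(3Z)-1-[(2R,3R)-3-{2-[(2S)-3,3-dimethyloxiran-2-yl]ethyl}-3-methyloxiran-2-yl]hepta-3,6-dien-3-yl]oxy}trimethylsilane | CC1(C)O[C@H]1CC[C@@]2(C)O[C@@H]2CC/C(O[Si](C)(C)C)=C/CC=C | intermediate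
34 | (3S,5aR,9aR)-2,2,5a-trimethyl-6-(prop-2-en-1-yl)-3-[(trimethylsilyl)oxy]octahydro-1-benzoxepin-7(2H)-one (C6 epimers) | C=CCC1[C@@]2(C)CC[C@H](O[Si](C)(C)C)C(C)(C)O[C@@H]2CCC1=O | intermediate
35 | (3S,5aR,6R,9aR)-3-hydroxy-2,2,5a-trimethyl-6-(prop-2-en-1-yl)octahydro-1-benzoxepin-7(2H)-one | C=CC[C@@H]1[C@@]2(C)CC[C@H](O)C(C)(C)O[C@@H]2CCC1=O | intermediate
36 | (3S,5aR,6R,7S,9aR)-2,2,5a,7-tetramethyl-6-(prop-2-en-1-yl)decahydro-1-benzoxepine-3,7-diol | C=CC[C@@H]1[C@@]2(C)CC[C@H](O)C(C)(C)O[C@@H]2CC[C@]1(C)O | intermediate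
37 | 3,7-bis(triethylsilyl) ether of 36 | C=CC[C@@H]1[C@@]2(C)CC[C@H](O[Si](CC)(CC)CC)C(C)(C)O[C@@H]2CC[C@]1(C)O[Si](CC)(CC)CC | intermediate
38 | 2-[(3S,5aR,6R,7S,9aR)-2,2,5a,7-tetramethyl-3,7-bis[(triethylsilyl)oxy]decahydro-1-benzoxepin-6-yl]ethan-1-ol | OCC[C@@H]1[C@@]2(C)CC[C@H](O[Si](CC)(CC)CC)C(C)(C)O[C@@H]2CC[C@]1(C)O[Si](CC)(CC)CC | intermediate
39 | (3S,5aR,6R,7S,9aR)-6-(2-iodoethyl)-2,2,5a,7-tetramethyl-3,7-bis[(triethylsilyl)oxy]decahydro-1-benzoxepine | ICC[C@@H]1[C@@]2(C)CC[C@H](O[Si](CC)(CC)CC)C(C)(C)O[C@@H]2CC[C@]1(C)O[Si](CC)(CC)CC | intermediate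
40 | the corresponding 2-lithioethyl compound | [Li]CC[C@@H]1[C@@]2(C)CC[C@H](O[Si](CC)(CC)CC)C(C)(C)O[C@@H]2CC[C@]1(C)O[Si](CC)(CC)CC | intermediate
41 | 1,2-adduct of 40 to the C5 carbonyl of 21 (tertiary carbinol, C5 epimers) | COC1=C(C)C(O)(CC[C@@H]2[C@@]3(C)CC[C@H](O[Si](CC)(CC)CC)C(C)(C)O[C@@H]3CC[C@]2(C)O[Si](CC)(CC)CC)C(C)(C)[C@@H]4CC[C@@](C)(O[Si](CC)(CC)CC)[C@@H]4C1 | intermediate
42 | coupled enone (name in step 29) | CC1=C(CC[C@@H]2[C@@]3(C)CC[C@H](O[Si](CC)(CC)CC)C(C)(C)O[C@@H]3CC[C@]2(C)O[Si](CC)(CC)CC)C(C)(C)[C@@H]4CC[C@@](C)(O[Si](CC)(CC)CC)[C@@H]4CC1=O | intermediate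
43 | (7S)-allylic alcohol, tris(triethylsilyl) ether of the target | CC1=C(CC[C@@H]2[C@@]3(C)CC[C@H](O[Si](CC)(CC)CC)C(C)(C)O[C@@H]3CC[C@]2(C)O[Si](CC)(CC)CC)C(C)(C)[C@@H]4CC[C@@](C)(O[Si](CC)(CC)CC)[C@@H]4C[C@@H]1O | intermediate
44 | target (name in step 31) | CC1=C(CC[C@@H]2[C@@]3(C)CC[C@H](O)C(C)(C)O[C@@H]3CC[C@]2(C)O)C(C)(C)[C@@H]2CC[C@@](C)(O)[C@@H]2C[C@@H]1O | target

## Totals and risks

Total step count: 31 (15 for the azulene half, 13 for the benzoxepine half, 3 after the halves meet).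
Longest linear sequence: 18 steps (steps 1–15, then 29–31).

The three steps most likely to fail:

**Step 11 (ketene cycloaddition next to the gem-dimethyl carbon).** The ring closure has to make a fully substituted carbon beside CMe2, and simple C-acylation of the enol ether may win. The fallback sets out from 15 and comes back at 19; it builds the seven-membered ring by ring-closing metathesis instead of ring expansion. Ozonolysis of 15 (O3, CH2Cl2/MeOH, –78 °C; Me2S) and esterification with Me3SiCHN2 give the aldehyde ester F1. Wittig homologation with Ph3P=CHOMe and hydrolysis with aq. HCl (which also removes the silyl group) give the homologous aldehyde F2. Methylenation with Ph3P=CH2 gives the allyl ester F3. 2-Propenyllithium (THF, –78 °C) converts the hindered ester into the isopropenyl ketone F4. The second-generation Grubbs catalyst closes this to the cycloheptenone F5. Epoxidation with H2O2/NaOH gives the epoxy ketone F6, which Pd(PPh3)4/dppe isomerises to the 1,3-dione 19; the route continues with step 14.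

**Step 24 (epoxide cascade).** Neither the substituted enol ether terminator nor this diastereomer of the diepoxide has direct precedent. The fallback sets out from 31 and comes back at 35; it uses the terminal enol ether of a methyl ketone, the terminator with literature precedent for this bicyclisation, and introduces the allyl group afterwards. MeMgBr converts 31 into the methyl ketone F7, and LDA/Me3SiCl gives the terminal silyl enol ether F8. Me3SiOTf with 2,6-di-tert-butyl-4-methylpyridine, then K2CO3/MeOH, gives the unsubstituted bicyclic hydroxy ketone F9. Kinetic enolisation away from the quaternary carbon (LDA, Me3SiCl) and Saegusa oxidation with Pd(OAc)2 give the enone F10. LDA then deprotonates the only α'-position left (C6) and allyl bromide gives the allyl enone F11. Conjugate reduction with [(Ph3P)CuH]6 and equilibration with K2CO3/MeOH return 35.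

**Step 29 (addition of a precious primary alkyllithium to a carbonyl flanked by CMe2 and a substituted alkene).** The fallback sets out from 19 and 40 and comes back at 44; it replaces carbonyl addition by a B-alkyl Suzuki–Miyaura coupling. L-Selectride reduces the less hindered C7 carbonyl of 19 from the convex face to the hydroxy ketone F12, and Et3SiOTf/2,6-lutidine gives the bis-silyl ether F13. KHMDS and PhNTf2 give the only possible enol triflate F14. The organolithium 40 is trapped with B-methoxy-9-BBN as the borate F15, which is coupled with F14 (Pd(dppf)Cl2, AsPh3, Cs2CO3, DMF/H2O) to the tetrasilyl ether F16; Bu4NF then gives 44.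

## Further compounds

F1 | step 11 | methyl 2-[(1R,2R,3R)-2-formyl-3-methyl-3-[(trimethylsilyl)oxy]cyclopentyl]-2-methylpropanoate | COC(=O)C(C)(C)[C@@H]1CC[C@@](C)(O[Si](C)(C)C)[C@@H]1C=O
F2 | step 11 | methyl 2-[(1R,2R,3R)-3-hydroxy-3-methyl-2-(2-oxoethyl)cyclopentyl]-2-methylpropanoate | COC(=O)C(C)(C)[C@@H]1CC[C@@](C)(O)[C@@H]1CC=O
F3 | step 11 | methyl 2-[(1R,2R,3R)-3-hydroxy-3-methyl-2-(prop-2-en-1-yl)cyclopentyl]-2-methylpropanoate | COC(=O)C(C)(C)[C@@H]1CC[C@@](C)(O)[C@@H]1CC=C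
F4 | step 11 | 4-[(1R,2R,3R)-3-hydroxy-3-methyl-2-(prop-2-en-1-yl)cyclopentyl]-2,4-dimethylpent-1-en-3-one | CC(=C)C(=O)C(C)(C)[C@@H]1CC[C@@](C)(O)[C@@H]1CC=C
F5 | step 11 | (1R,3aR,8aR)-1-hydroxy-1,4,4,6-tetramethyl-2,3,3a,4,8,8a-hexahydroazulen-5(1H)-one | CC1=CC[C@H]2[C@](C)(O)CC[C@H]2C(C)(C)C1=O
F6 | step 11 | 6,7-epoxide of F5 (epoxide epimers) | CC12OC1C[C@H]3[C@](C)(O)CC[C@H]3C(C)(C)C2=O
F7 | step 24 | 4-[(2R,3R)-3-{2-[(2S)-3,3-dimethyloxiran-2-yl]ethyl}-3-methyloxiran-2-yl]butan-2-one | CC1(C)O[C@H]1CC[C@@]2(C)O[C@@H]2CCC(C)=O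
F8 | step 24 | {[4-[(2R,3R)-3-{2-[(2S)-3,3-dimethyloxiran-2-yl]ethyl}-3-methyloxiran-2-yl]but-1-en-2-yl]oxy}trimethylsilane | CC1(C)O[C@H]1CC[C@@]2(C)O[C@@H]2CCC(=C)O[Si](C)(C)C
F9 | step 24 | (3S,5aR,9aR)-3-hydroxy-2,2,5a-trimethyloctahydro-1-benzoxepin-7(2H)-one | O=C1CC[C@H]2OC(C)(C)[C@@H](O)CC[C@]2(C)C1
F10 | step 24 | (3S,5aR,9aR)-3-hydroxy-2,2,5a-trimethyl-3,4,5,5a,6,9a-hexahydro-1-benzoxepin-7(2H)-one | O=C1C=C[C@H]2OC(C)(C)[C@@H](O)CC[C@]2(C)C1
F11 | step 24 | 6-(prop-2-en-1-yl) derivative of F10 (C6 epimers) | O=C1C=C[C@H]2OC(C)(C)[C@@H](O)CC[C@]2(C)C1CC=C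
F12 | step 29 | (1R,3aR,7S,8aR)-1,7-dihydroxy-1,4,4,6-tetramethyloctahydroazulen-5(1H)-one (C6 epimers) | CC1C(=O)C(C)(C)[C@@H]2CC[C@@](C)(O)[C@@H]2C[C@@H]1O
F13 | step 29 | 1,7-bis(triethylsilyl) ether of F12 | CC1C(=O)C(C)(C)[C@@H]2CC[C@@](C)(O[Si](CC)(CC)CC)[C@@H]2C[C@@H]1O[Si](CC)(CC)CC
F14 | step 29 | (1R,3aR,7S,8aR)-1,4,4,6-tetramethyl-1,7-bis[(triethylsilyl)oxy]-1,2,3,3a,4,7,8,8a-octahydroazulen-5-yl trifluoromethanesulfonate | CC1=C(OS(=O)(=O)C(F)(F)F)C(C)(C)[C@@H]2CC[C@@](C)(O[Si](CC)(CC)CC)[C@@H]2C[C@@H]1O[Si](CC)(CC)CC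
F15 | step 29 | lithium B-methoxy-B-[2-(benzoxepin-6-yl)ethyl]-9-borabicyclo[3.3.1]nonanate from 40 | [Li+].CO[B-]1(CC[C@@H]2[C@@]3(C)CC[C@H](O[Si](CC)(CC)CC)C(C)(C)O[C@@H]3CC[C@]2(C)O[Si](CC)(CC)CC)C4CCCC1CCC4
F16 | step 29 | tetrakis(triethylsilyl) ether of 44 | CC1=C(CC[C@@H]2[C@@]3(C)CC[C@H](O[Si](CC)(CC)CC)C(C)(C)O[C@@H]3CC[C@]2(C)O[Si](CC)(CC)CC)C(C)(C)[C@@H]4CC[C@@](C)(O[Si](CC)(CC)CC)[C@@H]4C[C@@H]1O[Si](CC)(CC)CC
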